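## Structural features

The target is a benzophenone: ring A, a hexasubstituted benzene, is joined through the ketone carbon C7 to ring B, a 3-hydroxyphenyl group. Ring A carries the aroyl group on C1, free hydroxyls on C2 and C6, a methyl ether on C4 and 3-methylbut-2-enyl (prenyl) groups on C3 and C5. Oxygen-bearing and carbon-bearing ring atoms therefore alternate, and a mirror plane runs through C1 and C4. There is no stereocentre, and both side-chain alkenes end in a gem-dimethyl group, so no alkene geometry has to be set. The fragile elements are the prenyl groups next to phenolic oxygens (protic or strong Lewis acid closes them to chromans, hydride-abstracting oxidants give chromenes, hydrogenation is excluded), the electron-rich core, and any aryl silyl ether next to an organometallic centre. The real difficulty is regiochemical: six ring positions must be filled, the oxygen on C4 must be told apart from those on C2 and C6, and C-prenylation of a phloroglucinol by aromatic substitution gives O/C and mono/bis mixtures. The key step uses the alternating 1,3,5-oxygen pattern: C4 and its oxygen come from a ketene carbonyl flanked by the prenyl-bearing carbons C3 and C5, O2 from a silyl ynol ether, O6 from the enol ether of a cyclobutenone, and C1 stays unsubstituted. The three oxygens thus leave ring formation as a free phenol, a silyl ether and an ethyl ether.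

## Logic of the disconnections

31 ⇒ 30 ⇒ 28. The two O–Si bonds of 30 (O2 of ring A, O3′ of ring B) are cut last, and before them the O6–CH2 bond of the ethyl ether in 28. This order is chosen because the ketone oxygen can activate the C6 ether only while O2 carries a bulky silyl group that cannot chelate; a free O2–H would hold the carbonyl on its own side. The gain is that every phenol stays masked through the organometallic and oxidative steps. The forward steps must de-ethylate without protic acid, leave the unchelated C4 methyl ether alone, and desilylate under conditions mild enough for a polyphenol.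

28 ⇒ 27 ⇒ 23 + 24. The C1–C7 bond is cut after C7 is taken back from ketone to carbinol. C1 is the only free carbon of ring A, and an acid-promoted acylation there would endanger both prenyl groups. C1 is therefore the nucleophile (C–Li from C–Br) and C7 arrives as the formyl carbon of 24. The cut divides the molecule into a ring A half and a ring B half. The forward steps must exchange bromine for lithium faster than the benzylic–allylic CH2 groups are deprotonated, add before silicon leaves O2, and oxidise a hindered, acid-labile carbinol under buffered conditions.

23 ⇒ 22 ⇒ 21. The C1–Br bond and the O4–CH3 bond are cut. 21 has exactly one free phenol (O4) and one ring C–H (C1), so neither operation involves a regiochemical choice. The demand is the order: O4 is capped first, because a free phenol beside a prenyl group would cyclise under electrophilic bromine, and the bromination must then prefer the arene to the side-chain alkenes.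

21 ⇒ 10 + 16. Three ring bonds are cut at once: C3–C4, C1–C2 and C4–C5. Ring A falls into a four-carbon piece (C4, C1, C6, C5 with O6 and the C5 prenyl group, 10) and a two-carbon piece (C3 with its prenyl group, C2 with its oxygen, 16). This is the largest gain of the route: a pentasubstituted benzene with two prenyl groups and three differently capped oxygens becomes two small fragments, and all regiochemistry is carried by the polarity of a ketene and an ynol ether. The demand is a thermal cascade in which 10 opens at a temperature that 16 survives and the ketene adds to the ynol ether in one orientation.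

10 ⇒ 7 + 8, then 7 ⇒ 6 ⇒ 5 ⇒ 1 + 2. In 10 the ring bonds C1–C2 and C3–C4 are cut (a ketene–alkyne [2+2] addition in reverse), leaving 7 as ketene source and the two-carbon ether 8. 7 goes back through 6 to 5, whose C2–C3 bond is cut by a [3,3] (Johnson–Claisen) disconnection to 1 and 2. These cuts reach bulk chemicals in four steps. The demands are trapping of a dimerisation-prone aldoketene (slow generation in excess 8) and handling of the γ,δ-unsaturated acid derivative without mineral acid.

16 ⇒ 13 ⇒ 11 + 12. The O–Si and C1–O bonds of the ynol ether are cut, then the C3–C4 bond between the propargylic carbon and the allyl unit. Cutting at the acetylide oxygen keeps the chain at seven carbons. A Kowalski-type one-carbon homologation of 5 to an ynolate would insert a CH2 and give the homoprenyl analogue of 16, which would end as a homoprenyl group on C3 of the target; that route is therefore not used. The forward steps need attack of the alkynyl metal at the primary end of 12 and O-selective silylation of the ynolate, secured by a bulky silyl triflate.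

## Other disconnections considered

Alternative 1: The cut is at C1–C7 together with the C2–O bond, so ring A is traced to an aryne. In the forward step fluoride releases the aryne from the silylaryl triflate A2; the carboxylate of acid A3 adds at the aryne carbon remote from the flanking methoxy group, and the aryl anion takes the acyl group from oxygen. This is a formal insertion into the acid C–O bond and gives benzophenone A1.
- In its favour: one operation makes the diaryl ketone with the 2-hydroxy-4,6-dioxygenated pattern correctly placed, from stable aromatic pieces, with no organolithium and no oxidation.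
- Against it here: A1 has neither prenyl group. Double C-prenylation at C3 and C5 of a chelated, acyl-deactivated phenol competes with O-alkylation. The benzyl ether can no longer be hydrogenolysed once prenyl groups are present. The C6 methyl ether would have to be cut beside the C4 methyl ether when the carbonyl is already tied to the C2 hydroxyl.
- Comparison: structurally it makes the C1–C7 bond first and the prenyl bonds last, the reverse of the chosen plan, and it builds no ring. Mechanistically it is a polar aryne capture with acyl shift against a pericyclic cascade. On step economy it is better than the chosen plan for the ketone itself (one step against steps 9–11). It is expected to lose that lead in the prenylation and deprotection stages, which the chosen plan settles during ring construction.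

Alternative 2: The cut removes the CH2–CH bond of each prenyl side chain. In the forward step the bis-ammonium salt A4 (from twofold Mannich aminomethylation of the parent diphenol and N-quaternisation) is treated with excess alkenyl Grignard reagent A5 and a catalytic copper salt. Deprotonation and loss of the amine give an ortho-quinone methide, the isobutenyl group adds to its exocyclic carbon, the ring re-aromatises, and the same happens on the other side to give A6.
- In its favour: the regiochemistry is unambiguous, because aminomethylation can only go to C3 and C5. O-prenylation and chroman formation are avoided. The C4 methyl ether can be set early by para-selective methylation of a simple 2,4,6-trihydroxybenzophenone, so no ethyl ether has to be cut. A6 is one desilylation from 31.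
- Against it here: a diaryl ketone is exposed to excess Grignard reagent, protected only by its magnesium chelate and by hindrance. The quinone methides are cross-conjugated with the acyl group and can dimerise. The double Mannich reaction on an acyl-deactivated ring and clean N-quaternisation beside free phenols are both open questions.
- Comparison: structurally all substituents are added to a preformed arene and no ring is built. Mechanistically it is a stepwise elimination and conjugate addition. On step economy it is the equal of the chosen plan or better, and it avoids the ethyl-ether cleavage. The chosen plan is stronger where positions and oxygen differentiation are fixed by construction and not by the selectivity of aromatic substitution.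

Alternative 3: The cut opens ring A at C2–C3 and C5–C6, separating a malonyl unit (C1, C2, C6) from a ketone-derived unit (C3, C4, C5) that carries both prenyl groups. In the forward step the enol ether A8 of ketone A7 is C-acylated at both α-carbons by malonyl dichloride A9; the ring closes, the O-methyl group is lost and enolisation gives triol A10.
- In its favour: like the chosen plan it builds ring A with both prenyl groups in place, and it does so from a symmetrical ketone and a bulk reagent in very few steps.
- Against it here: O-acylation to pyranones competes with C-acylation. Acid is set free beside two trisubstituted alkenes and, after aromatisation, beside ortho-prenyl phenols. A10 has three free hydroxyls, and the one to be methylated (on C4, between the prenyl groups) is the most hindered. The aroyl group would have to be introduced under Friedel–Crafts or Hoesch conditions, and only then would the greater acidity of the unchelated para hydroxyl allow selective methylation.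
- Comparison: structurally it is the equal of the chosen plan as a ring-forming approach that places both prenyl groups during ring synthesis. Mechanistically it is a polar double acylation and condensation against a pericyclic cascade. On step economy it reaches A10 in fewer steps than the chosen plan needs for 21, which is better. 21, however, arrives with three differently capped oxygens and without acid, and the end game depends on exactly that.

Key step: step 7

Assumption: ethoxyethyne (hexane solution), ethynylmagnesium bromide (THF solution), 1-bromo-3-methylbut-2-ene and 3-[tert-butyl(dimethyl)silyloxy]benzaldehyde are taken as catalogue compounds; "racemic" marks centres that are erased before the target.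

Remark on the carbon count: the ynol ether 16 is made from the seven-carbon alkyne 13 and not by one-carbon homologation of ester 5, which would add a CH2 group.

## Route

Step 1
Reactants: 1 2-methylbut-3-en-2-ol; 2 triethyl orthoacetate
Product: 5 ethyl 5-methylhex-4-enoate, via mixed orthoester 3 (not isolated), via ketene acetal 4 (not isolated)
Conditions: EtCO2H (cat.), neat, 140 °C, EtOH distilled off
Reagents that add atoms: none
Why: Johnson–Claisen rearrangement: acid-catalysed exchange gives 3, loss of EtOH gives 4, and its chair-like [3,3] shift forms the C2–C3 bond of the ester and moves the alkene to the trisubstituted position, which has no geometry.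

Step 2
Reactants: 5 ethyl 5-methylhex-4-enoate
Product: 6 sodium 5-methylhex-4-enoate
Conditions: NaOH (1.05 equiv), EtOH–H2O, 50 °C; evaporate, dry by toluene azeotrope
Reagents that add atoms: sodium hydroxide, [Na+].[OH-]
Why: Ester saponification; the dry salt is kept because the free γ,δ-unsaturated acid can lactonise through protonation of its alkene under mineral acid.

Step 3
Reactants: 6 sodium 5-methylhex-4-enoate
Product: 7 5-methylhex-4-enoyl chloride
Conditions: (COCl)2, DMF (cat.), CH2Cl2, 0 °C → rt; filter, distil
Reagents that add atoms: oxalyl chloride, ClC(=O)C(=O)Cl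
Why: Acid chloride formation from a carboxylate salt: the acyl chlorooxalate collapses to 7, CO, CO2 and NaCl, so no HCl is released beside the alkene.

Step 4
Reactants: 7 5-methylhex-4-enoyl chloride; 8 ethoxyethyne
Product: 10 3-ethoxy-4-(3-methylbut-2-en-1-yl)cyclobut-2-en-1-one (racemic), via prenylketene 9 (not isolated)
Conditions: Et3N, 8 (2 equiv), Et2O, slow addition of 7, 0 °C → rt
Reagents that add atoms: none
Why: Dehydrochlorination gives aldoketene 9, which is trapped in a ketene–alkynyl ether [2+2] cycloaddition: the terminal carbon of 8 bonds to the ketene carbonyl carbon and the oxygen-bearing carbon to the ketene α-carbon, placing ethoxy on C3 and prenyl on C4; slow addition into excess 8 limits ketene dimerisation, and the racemic C4 centre is destroyed in step 7.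

Step 5
Reactants: 11 ethynylmagnesium bromide; 12 1-bromo-3-methylbut-2-ene
Product: 13 5-methylhex-4-en-1-yne
Conditions: 11 (3 equiv), CuCl (5 mol%), THF, 0 → 40 °C; fractional distillation
Reagents that add atoms: none
Why: Copper-catalysed coupling of an alkynyl Grignard reagent with a primary allylic bromide; the alkynyl group is delivered to the unhindered CH2 terminus and not to the tertiary carbon, and the excess of 11 suppresses a second alkylation.

Step 6
Reactants: 13 5-methylhex-4-en-1-yne
Product: 16 triisopropyl[(5-methylhex-4-en-1-yn-1-yl)oxy]silane, via lithium acetylide 14 (not isolated), via lithium ynolate 15 (not isolated)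
Conditions: n-BuLi, THF, −78 °C; t-BuOOLi (from t-BuOOH and LiN(SiMe3)2), −78 → 0 °C; i-Pr3SiOTf, −78 → 0 °C; filtration through Et3N-deactivated silica
Reagents that add atoms: tert-butyl hydroperoxide, CC(C)(C)OO; triisopropylsilyl trifluoromethanesulfonate, CC(C)[Si](OS(=O)(=O)C(F)(F)F)(C(C)C)C(C)C
Why: Oxidation of a lithium acetylide to a lithium ynolate with lithium tert-butyl peroxide (the acetylide carbon attacks the lithiated peroxide oxygen and expels tert-butoxide), then O-silylation by the bulky silyl triflate; the seven-carbon chain of 13 is kept unchanged.

Step 7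
Reactants: 10 3-ethoxy-4-(3-methylbut-2-en-1-yl)cyclobut-2-en-1-one; 16 triisopropyl[(5-methylhex-4-en-1-yn-1-yl)oxy]silane
Product: 21 3-ethoxy-2,6-bis(3-methylbut-2-en-1-yl)-5-(triisopropylsilyloxy)phenol, via vinylketene 17 (not isolated), via vinylcyclobutenone 18 (not isolated), via dienylketene 19 (not isolated), via cyclohexadienone 20 (not isolated)
Conditions: 16 (1.3 equiv), toluene (degassed), 80 → 110 °C, sealed vessel
Reagents that add atoms: none
Why: This is a Danheiser benzannulation of a cyclobutenone with a siloxyalkyne. Heating opens 10 by 4π conrotatory cleavage of its C1–C4 bond to vinylketene 17, the prenyl group turning outward. The ketene C=C adds to 16 in a polar [2+2] cycloaddition: the prenyl-bearing alkyne carbon, made nucleophilic by the silyloxy group, bonds to the ketene carbonyl carbon (ring bond C3–C4) and the oxygen-bearing carbon to the ketene α-carbon (ring bond C1–C2), giving 18. A second, reversible 4π opening gives dienylketene 19, and only the rotamer with the alkoxydienyl chain turned inward can react further. Ring A closes by thermal disrotatory 6π electrocyclisation between the ketene carbon and the prenyl-bearing terminus (ring bond C4–C5, a six-membered carbocycle), and dienone 20 enolises irreversibly to phenol 21. No stereocentre remains, since the centres of 10, 18 and 20 all become sp2. The step needs one orientation in the [2+2] event, secured by the polarisation of the ynol ether, and preference for the ynol ether over the unactivated trisubstituted alkenes, secured by its much higher nucleophilicity. The two ortho prenyl groups shield the new hydroxyl from acylation by ketene intermediates.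

Step 8
Reactants: 21 3-ethoxy-2,6-bis(3-methylbut-2-en-1-yl)-5-(triisopropylsilyloxy)phenol
Product: 22 [5-ethoxy-3-methoxy-2,4-bis(3-methylbut-2-en-1-yl)phenoxy]triisopropylsilane
Conditions: MeI, K2CO3, acetone, 50 °C
Reagents that add atoms: iodomethane, CI
Why: Williamson O-methylation of the only free phenol; the aryl silyl ether and the ethyl ether are inert, and capping O4 removes the free ortho-prenyl phenol before any electrophile is used.

Step 9
Reactants: 22 [5-ethoxy-3-methoxy-2,4-bis(3-methylbut-2-en-1-yl)phenoxy]triisopropylsilane
Product: 23 [2-bromo-3-ethoxy-5-methoxy-4,6-bis(3-methylbut-2-en-1-yl)phenoxy]triisopropylsilane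
Conditions: NBS (1.0 equiv), CH2Cl2, −78 → −20 °C, dark
Reagents that add atoms: N-bromosuccinimide, O=C1CCC(=O)N1Br
Why: Electrophilic aromatic bromination at the single free ring carbon, which is ortho, ortho and para to three oxygen donors and far more nucleophilic than the alkenes; with no free hydroxyl or added nucleophile, bromonium ions on the side chains have no productive outlet at low temperature.

Step 10
Reactants: 23 [2-bromo-3-ethoxy-5-methoxy-4,6-bis(3-methylbut-2-en-1-yl)phenoxy]triisopropylsilane; 24 3-[tert-butyl(dimethyl)silyloxy]benzaldehyde
Product: 27 {3-[tert-butyl(dimethyl)silyloxy]phenyl}[2-ethoxy-4-methoxy-3,5-bis(3-methylbut-2-en-1-yl)-6-(triisopropylsilyloxy)phenyl]methanol (racemic), via aryllithium 25 (not isolated), via lithium alkoxide 26 (not isolated)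
Conditions: t-BuLi (2.05 equiv), Et2O, −78 °C; 24, −78 °C; aq NH4Cl at −78 °C
Reagents that add atoms: none
Why: Bromine–lithium exchange at −78 °C is much faster than deprotonation of the benzylic–allylic CH2 groups, and 25 adds to the unhindered aldehyde; the cold quench of 26 prevents migration of silicon from O2 to the lithiated carbon or to the new alkoxide, and the racemic carbinol centre is removed in step 11.

Step 11
Reactants: 27 {3-[tert-butyl(dimethyl)silyloxy]phenyl}[2-ethoxy-4-methoxy-3,5-bis(3-methylbut-2-en-1-yl)-6-(triisopropylsilyloxy)phenyl]methanol
Product: 28 {3-[tert-butyl(dimethyl)silyloxy]phenyl}[2-ethoxy-4-methoxy-3,5-bis(3-methylbut-2-en-1-yl)-6-(triisopropylsilyloxy)phenyl]methanone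
Conditions: Dess–Martin periodinane, pyridine, CH2Cl2, 0 °C → rt
Reagents that add atoms: none
Why: Dess–Martin oxidation of a secondary diarylmethanol; the pyridine buffer prevents acid ionisation of the electron-rich benzhydrol, and the periodinane leaves prenyl groups and silyl ethers alone.

Step 12
Reactants: 28 {3-[tert-butyl(dimethyl)silyloxy]phenyl}[2-ethoxy-4-methoxy-3,5-bis(3-methylbut-2-en-1-yl)-6-(triisopropylsilyloxy)phenyl]methanone
Product: 30 {3-[tert-butyl(dimethyl)silyloxy]phenyl}[2-hydroxy-4-methoxy-3,5-bis(3-methylbut-2-en-1-yl)-6-(triisopropylsilyloxy)phenyl]methanone, via magnesium phenolate 29 (not isolated)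
Conditions: MgI2·OEt2 (4 equiv), toluene, 80 °C, argon sweep; aq NH4Cl
Reagents that add atoms: none
Why: Chelation-controlled dealkylation of an aryl ether ortho to a carbonyl: Mg bridges the ketone and ethoxy oxygens, iodide displaces the ethyl group (SN2) and volatile EtI is swept out; the C4 methyl ether cannot chelate, no protic acid is present to cyclise the prenyl groups, and the step precedes desilylation because a free C2 hydroxyl would hold the carbonyl in its own chelate.

Step 13
Reactants: 30 {3-[tert-butyl(dimethyl)silyloxy]phenyl}[2-hydroxy-4-methoxy-3,5-bis(3-methylbut-2-en-1-yl)-6-(triisopropylsilyloxy)phenyl]methanone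
Product: 31 [2,6-dihydroxy-4-methoxy-3,5-bis(3-methylbut-2-en-1-yl)phenyl](3-hydroxyphenyl)methanone
Conditions: Bu4NF, AcOH, THF, 0 °C → rt
Reagents that add atoms: none
Why: Fluoride cleavage of both aryl silyl ethers, driven by Si–F bond formation; the acetic acid buffer keeps the polyphenol from standing as an oxidisable phenoxide and leaves alkenes and ketone untouched.

## Compound list

1 | 2-methylbut-3-en-2-ol | C=CC(C)(C)O | starting material
2 | triethyl orthoacetate | CCOC(C)(OCC)OCC | starting material
3 | 3-(1,1-diethoxyethoxy)-3-methylbut-1-ene | CCOC(C)(OCC)OC(C)(C)C=C | intermediate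
4 | 3-[(1-ethoxyethenyl)oxy]-3-methylbut-1-ene | C=C(OCC)OC(C)(C)C=C | intermediate
5 | ethyl 5-methylhex-4-enoate | CCOC(=O)CCC=C(C)C | intermediate
6 | sodium 5-methylhex-4-enoate | [Na+].[O-]C(=O)CCC=C(C)C | intermediate
7 | 5-methylhex-4-enoyl chloride | ClC(=O)CCC=C(C)C | intermediate
8 | ethoxyethyne | C#COCC | starting material
9 | 5-methylhexa-1,4-dien-1-one | O=C=CCC=C(C)C | intermediate
10 | 3-ethoxy-4-(3-methylbut-2-en-1-yl)cyclobut-2-en-1-one (racemic) | O=C1C=C(OCC)C1CC=C(C)C | intermediate
11 | ethynylmagnesium bromide | C#C[Mg]Br | starting material
12 | 1-bromo-3-methylbut-2-ene | CC(C)=CCBr | starting material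
13 | 5-methylhex-4-en-1-yne | C#CCC=C(C)C | intermediate
14 | (5-methylhex-4-en-1-yn-1-yl)lithium | [Li]C#CCC=C(C)C | intermediate
15 | lithium 5-methylhex-4-en-1-yn-1-olate | [Li]OC#CCC=C(C)C | intermediate
16 | triisopropyl[(5-methylhex-4-en-1-yn-1-yl)oxy]silane | CC(C)=CCC#CO[Si](C(C)C)(C(C)C)C(C)C | intermediate
17 | (3Z)-3-ethoxy-7-methylocta-1,3,6-trien-1-one | O=C=C/C(OCC)=C/CC=C(C)C | intermediate
18 | 4-[(1Z)-1-ethoxy-5-methylhexa-1,4-dien-1-yl]-2-(3-methylbut-2-en-1-yl)-3-(triisopropylsilyloxy)cyclobut-2-en-1-one (racemic) | O=C1C(CC=C(C)C)=C(O[Si](C(C)C)(C(C)C)C(C)C)C1/C(OCC)=C/CC=C(C)C | intermediate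
19 | (3E,5Z)-5-ethoxy-9-methyl-2-(3-methylbut-2-en-1-yl)-3-(triisopropylsilyloxy)deca-1,3,5,8-tetraen-1-one | O=C=C(CC=C(C)C)/C(O[Si](C(C)C)(C(C)C)C(C)C)=C\C(OCC)=C\CC=C(C)C | intermediate
20 | 5-ethoxy-2,6-bis(3-methylbut-2-en-1-yl)-3-(triisopropylsilyloxy)cyclohexa-2,4-dien-1-one (racemic) | O=C1C(CC=C(C)C)=C(O[Si](C(C)C)(C(C)C)C(C)C)C=C(OCC)C1CC=C(C)C | intermediate
21 | 3-ethoxy-2,6-bis(3-methylbut-2-en-1-yl)-5-(triisopropylsilyloxy)phenol | Oc1c(CC=C(C)C)c(O[Si](C(C)C)(C(C)C)C(C)C)cc(OCC)c1CC=C(C)C | intermediate
22 | [5-ethoxy-3-methoxy-2,4-bis(3-methylbut-2-en-1-yl)phenoxy]triisopropylsilane | COc1c(CC=C(C)C)c(O[Si](C(C)C)(C(C)C)C(C)C)cc(OCC)c1CC=C(C)C | intermediate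
23 | [2-bromo-3-ethoxy-5-methoxy-4,6-bis(3-methylbut-2-en-1-yl)phenoxy]triisopropylsilane | COc1c(CC=C(C)C)c(O[Si](C(C)C)(C(C)C)C(C)C)c(Br)c(OCC)c1CC=C(C)C | intermediate
24 | 3-[tert-butyl(dimethyl)silyloxy]benzaldehyde | O=Cc1cccc(O[Si](C)(C)C(C)(C)C)c1 | starting material
25 | [2-ethoxy-4-methoxy-3,5-bis(3-methylbut-2-en-1-yl)-6-(triisopropylsilyloxy)phenyl]lithium | COc1c(CC=C(C)C)c(O[Si](C(C)C)(C(C)C)C(C)C)c([Li])c(OCC)c1CC=C(C)C | intermediate
26 | lithium {3-[tert-butyl(dimethyl)silyloxy]phenyl}[2-ethoxy-4-methoxy-3,5-bis(3-methylbut-2-en-1-yl)-6-(triisopropylsilyloxy)phenyl]methanolate (racemic) | [Li]OC(c1cccc(O[Si](C)(C)C(C)(C)C)c1)c1c(OCC)c(CC=C(C)C)c(OC)c(CC=C(C)C)c1O[Si](C(C)C)(C(C)C)C(C)C | intermediate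
27 | {3-[tert-butyl(dimethyl)silyloxy]phenyl}[2-ethoxy-4-methoxy-3,5-bis(3-methylbut-2-en-1-yl)-6-(triisopropylsilyloxy)phenyl]methanol (racemic) | OC(c1cccc(O[Si](C)(C)C(C)(C)C)c1)c1c(OCC)c(CC=C(C)C)c(OC)c(CC=C(C)C)c1O[Si](C(C)C)(C(C)C)C(C)C | intermediate
28 | {3-[tert-butyl(dimethyl)silyloxy]phenyl}[2-ethoxy-4-methoxy-3,5-bis(3-methylbut-2-en-1-yl)-6-(triisopropylsilyloxy)phenyl]methanone | O=C(c1cccc(O[Si](C)(C)C(C)(C)C)c1)c1c(OCC)c(CC=C(C)C)c(OC)c(CC=C(C)C)c1O[Si](C(C)C)(C(C)C)C(C)C | intermediate
29 | iodomagnesium 2-{3-[tert-butyl(dimethyl)silyloxy]benzoyl}-5-methoxy-4,6-bis(3-methylbut-2-en-1-yl)-3-(triisopropylsilyloxy)phenolate | O=C(c1cccc(O[Si](C)(C)C(C)(C)C)c1)c1c(O[Mg]I)c(CC=C(C)C)c(OC)c(CC=C(C)C)c1O[Si](C(C)C)(C(C)C)C(C)C | intermediate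
30 | {3-[tert-butyl(dimethyl)silyloxy]phenyl}[2-hydroxy-4-methoxy-3,5-bis(3-methylbut-2-en-1-yl)-6-(triisopropylsilyloxy)phenyl]methanone | O=C(c1cccc(O[Si](C)(C)C(C)(C)C)c1)c1c(O)c(CC=C(C)C)c(OC)c(CC=C(C)C)c1O[Si](C(C)C)(C(C)C)C(C)C | intermediate
31 | [2,6-dihydroxy-4-methoxy-3,5-bis(3-methylbut-2-en-1-yl)phenyl](3-hydroxyphenyl)methanone | COc1c(CC=C(C)C)c(O)c(C(=O)c2cccc(O)c2)c(O)c1CC=C(C)C | target

## Step count and least certain steps

Total step count: 13. Longest linear sequence: 11 steps (steps 1–4 and 7–13); steps 5 and 6 form the second branch.

Step 7 (key step). The electrocyclic opening of 10, a vinylogous ester, may need a temperature at which 16 isomerises by a shift of silicon from oxygen to carbon or is hydrolysed. Vinylketene 17 would then form too slowly and be lost to self-addition; a 1,5-hydrogen shift in the rotamer of 17 with the side chain turned inward is a second leak. The fallback sets out from 12 and 16 and comes back at 17, and so at 21. It generates the same vinylketene at or below room temperature from an open-chain acid chloride. The dianion of ethyl acetoacetate (NaH, then n-BuLi, THF, 0 °C) is alkylated at its terminal carbon with 12 to give ethyl 7-methyl-3-oxooct-6-enoate F1. Triethyl orthoformate with a trace of acid in ethanol turns it into ethyl (2E)-3-ethoxy-7-methylocta-2,6-dienoate F2. KOH gives potassium (2E)-3-ethoxy-7-methylocta-2,6-dienoate F3, and oxalyl chloride gives (2E)-3-ethoxy-7-methylocta-2,6-dienoyl chloride F4. Et3N in toluene then removes hydrogen chloride from F4 by 1,4-elimination in the presence of 16. This forms 17 directly; the [2+2] addition to 18 can proceed at room temperature and gentle warming completes the sequence to 21. All operations are established types: γ-alkylation of a β-keto ester dianion, enol ether formation, saponification, and dehydrohalogenation of a 3-alkoxyalk-2-enoyl chloride to an alkoxyvinylketene.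

Step 9. Electrophilic bromine may attack the trisubstituted alkenes, with capture of the bromonium ion by a neighbouring ether oxygen and loss of its O-substituent (bromochroman formation), or may attack a substituted ring carbon. The fallback sets out from 22 and comes back at 27, replacing steps 9 and 10. It uses a weaker carbon electrophile and reverses the polarity of the ring coupling. Vilsmeier–Haack formylation (POCl3, DMF, 0 °C to room temperature, then aqueous NaOAc) gives 2-ethoxy-4-methoxy-3,5-bis(3-methylbut-2-en-1-yl)-6-(triisopropylsilyloxy)benzaldehyde F5. Ring B then enters as the nucleophile {3-[tert-butyl(dimethyl)silyloxy]phenyl}magnesium bromide F6 (from the corresponding aryl bromide and Mg in THF), whose addition to F5 gives 27.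

Step 12. Two processes may defeat the step. Iodide displacement at an ethyl carbon is slower than at methyl. The doubly ortho-substituted diaryl ketone is also twisted, which may hinder chelation. Prolonged heating could then remove the C2 silyl ether, after which the carbonyl is held by O2 and de-ethylation stalls. The fallback sets out from 23 and comes back at 30, replacing steps 10–12. It moves the de-ethylation to a flat, unhindered formyl chelate before ring B is attached. Bromine–lithium exchange on 23 (t-BuLi, −78 °C) and DMF give aldehyde F5. MgI2·OEt2 then cleaves the ethyl ether within the formyl chelate to give 2-hydroxy-4-methoxy-3,5-bis(3-methylbut-2-en-1-yl)-6-(triisopropylsilyloxy)benzaldehyde F7. Grignard reagent F6 (2.2 equiv, the first equivalent deprotonating the phenol) adds to give 2-[{3-[tert-butyl(dimethyl)silyloxy]phenyl}(hydroxy)methyl]-5-methoxy-4,6-bis(3-methylbut-2-en-1-yl)-3-(triisopropylsilyloxy)phenol F8. MnO2 in CH2Cl2 oxidises the benzylic carbinol selectively to 30. This removes the steric part of the problem; the slower displacement at ethyl remains.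

Step 5. The alkynyl group may attack the tertiary end of the allyl system, the product acetylide may be alkylated a second time, and volatile 13 may be lost on isolation. The fallback sets out from 5 and comes back at 15, and so at 16, replacing steps 5 and 6. It makes the ynolate from the ester that already feeds the other branch. LiN(i-Pr)2 in THF at −78 °C followed by 1,2-dibromotetrachloroethane gives ethyl 2-bromo-5-methylhex-4-enoate F9, and repetition gives ethyl 2,2-dibromo-5-methylhex-4-enoate F10. t-BuLi (4 equiv, THF, −78 → 0 °C) effects double bromine–lithium exchange with loss of ethoxide, giving ynolate 15, which i-Pr3SiOTf silylates on oxygen to 16. The α-carbon of the ester becomes the prenyl-bearing alkyne carbon, so the seven-carbon count is kept.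

## Further compounds

F1 | step 7 | ethyl 7-methyl-3-oxooct-6-enoate | CCOC(=O)CC(=O)CCC=C(C)C
F2 | step 7 | ethyl (2E)-3-ethoxy-7-methylocta-2,6-dienoate | CCOC(=O)/C=C(OCC)\CCC=C(C)C
F3 | step 7 | potassium (2E)-3-ethoxy-7-methylocta-2,6-dienoate | [K+].[O-]C(=O)/C=C(OCC)\CCC=C(C)C
F4 | step 7 | (2E)-3-ethoxy-7-methylocta-2,6-dienoyl chloride | ClC(=O)/C=C(OCC)\CCC=C(C)C
F5 | step 9 | 2-ethoxy-4-methoxy-3,5-bis(3-methylbut-2-en-1-yl)-6-(triisopropylsilyloxy)benzaldehyde | O=Cc1c(OCC)c(CC=C(C)C)c(OC)c(CC=C(C)C)c1O[Si](C(C)C)(C(C)C)C(C)C
F6 | step 9 | {3-[tert-butyl(dimethyl)silyloxy]phenyl}magnesium bromide | Br[Mg]c1cccc(O[Si](C)(C)C(C)(C)C)c1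
F7 | step 12 | 2-hydroxy-4-methoxy-3,5-bis(3-methylbut-2-en-1-yl)-6-(triisopropylsilyloxy)benzaldehyde | O=Cc1c(O)c(CC=C(C)C)c(OC)c(CC=C(C)C)c1O[Si](C(C)C)(C(C)C)C(C)C
F8 | step 12 | 2-[{3-[tert-butyl(dimethyl)silyloxy]phenyl}(hydroxy)methyl]-5-methoxy-4,6-bis(3-methylbut-2-en-1-yl)-3-(triisopropylsilyloxy)phenol (racemic) | OC(c1cccc(O[Si](C)(C)C(C)(C)C)c1)c1c(O)c(CC=C(C)C)c(OC)c(CC=C(C)C)c1O[Si](C(C)C)(C(C)C)C(C)C
F9 | step 5 | ethyl 2-bromo-5-methylhex-4-enoate (racemic) | CCOC(=O)C(Br)CC=C(C)C
F10 | step 5 | ethyl 2,2-dibromo-5-methylhex-4-enoate | CCOC(=O)C(Br)(Br)CC=C(C)C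
A1 | alternative 1 | [3-(benzyloxy)phenyl](2-hydroxy-4,6-dimethoxyphenyl)methanone | COc1cc(O)c(C(=O)c2cccc(OCc3ccccc3)c2)c(OC)c1
A2 | alternative 1 | 3,5-dimethoxy-2-(trimethylsilyl)phenyl trifluoromethanesulfonate | COc1cc(OC)c([Si](C)(C)C)c(OS(=O)(=O)C(F)(F)F)c1
A3 | alternative 1 | 3-(benzyloxy)benzoic acid | OC(=O)c1cccc(OCc2ccccc2)c1
A4 | alternative 2 | [5-{3-[tert-butyl(dimethyl)silyloxy]benzoyl}-4,6-dihydroxy-2-methoxy-1,3-phenylene]bis(N,N,N-trimethylmethanaminium) diiodide | COc1c(C[N+](C)(C)C)c(O)c(C(=O)c2cccc(O[Si](C)(C)C(C)(C)C)c2)c(O)c1C[N+](C)(C)C.[I-].[I-]
A5 | alternative 2 | (2-methylprop-1-en-1-yl)magnesium bromide | CC(C)=C[Mg]Br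
A6 | alternative 2 | {3-[tert-butyl(dimethyl)silyloxy]phenyl}[2,6-dihydroxy-4-methoxy-3,5-bis(3-methylbut-2-en-1-yl)phenyl]methanone | COc1c(CC=C(C)C)c(O)c(C(=O)c2cccc(O[Si](C)(C)C(C)(C)C)c2)c(O)c1CC=C(C)C
A7 | alternative 3 | 2,10-dimethylundeca-2,9-dien-6-one | CC(C)=CCCC(=O)CCC=C(C)C
A8 | alternative 3 | 6-methoxy-2,10-dimethylundeca-2,5,9-triene (enol ether, either geometry) | CC(C)=CCC=C(OC)CCC=C(C)C
A9 | alternative 3 | malonyl dichloride | ClC(=O)CC(=O)Cl
A10 | alternative 3 | 2,4-bis(3-methylbut-2-en-1-yl)benzene-1,3,5-triol | Oc1cc(O)c(CC=C(C)C)c(O)c1CC=C(C)C
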